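**Retrosynthetic overview**
1. C13=C14 is made last by cross-metathesis (CM) of a C1–C13 chain olefin with an aryl isopropenyl ketone; C2=C3 by CM with acrylic acid; C4–C5 and C11–C12 by two (Z)-crotylborations.
2. The C6–C10 stereopentad is a meso array, traced to the meso cyclohexanone 8. Key step: a catalytic enantioselective, desymmetrising one-carbon ring expansion (1,2-shift) of 8 to the cycloheptenyl silyl ether 10; ozonolysis then cuts the ring to a C5 aldehyde / C11 ester.
3. Ketone 8 comes from all-cis hydrogenation of 2,4,6-trimethylphloroglucinol, itself from a [3+3] annulation of pentan-3-one with methylmalonyl dichloride.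
4. Arene: Diels–Alder of benzoquinone with a 2-siloxydiene and aromatisation, C5 bromination, azide amination, carbonylative Stille coupling.
5. Ring order: phloroglucinol ring (step 1) → cyclohexane (2) → 1,3-dioxane (3) → seven-membered ring by expansion (5), opened in step 6; separately, the benzenoid ring of the naphthoquinone (11).

Convention: chain carbons are numbered C1 (CO2H) to C15 (aryl C=O) as in the target; the arene is numbered as a 2-amino-5-acyl-6-hydroxy-7-methyl-1,4-naphthoquinone.
Assumption: the sense of induction of the new catalyst in step 5 cannot be predicted; the ligand antipode that gives 10 (not ent-10) is used, both antipodes being available.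

**Step 1**
Reactants: 1 pentan-3-one; 2 methylmalonyl dichloride
Product: 5 2,4,6-trimethylbenzene-1,3,5-triol, via silyl enol ether 3 (not isolated), via mono-silyl ether 4 (not isolated)
Conditions: 1, TBSOTf, Et3N, CH2Cl2, 0 °C, pentane extraction; then 2, Et2O, −20 °C → rt; then 3 M HCl, THF, 40 °C
Reagents that add atoms: none
Why: Effenberger-type [3+3] α,α′-annulation: the enol ether is C-acylated by one acid chloride, the derived cross-conjugated dienol ether closes onto the second, and the cyclohexane-1,3,5-trione aromatises (no stereocentre).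

**Step 2**
Reactants: 5 2,4,6-trimethylbenzene-1,3,5-triol
Product: 6 all-cis-2,4,6-trimethylcyclohexane-1,3,5-triol
Conditions: H2 (60 bar), 5% Rh/Al2O3, i-PrOH, 60 °C
Reagents that add atoms: none
Why: Heterogeneous arene hydrogenation delivers all hydrogens to the metal-bound face, giving the all-cis isomer (three equatorial Me, three axial OH); this fixes the relative configuration of C6–C10 in an achiral compound.

**Step 3**
Reactants: 6 all-cis-2,4,6-trimethylcyclohexane-1,3,5-triol
Product: 7 meso mono-acetonide 3,3,6,8,9-pentamethyl-2,4-dioxabicyclo[3.3.1]nonan-7-ol (all carbocycle substituents cis)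
Conditions: Me2C(OMe)2, CSA (cat.), acetone, 4 Å MS, 40 °C
Reagents that add atoms: 2,2-dimethoxypropane COC(C)(C)OC
Why: Acetonide formation across two of the three equivalent syn-axial hydroxyls (any pair gives the same meso product; the dioxane twists to seat its endo methyl), leaving one OH free.

**Step 4**
Reactants: 7 meso acetonide alcohol
Product: 8 meso 3,3,6,8,9-pentamethyl-2,4-dioxabicyclo[3.3.1]nonan-7-one
Conditions: TPAP (5 mol %), NMO, 4 Å MS, CH2Cl2, rt
Reagents that add atoms: none
Why: Ley–Griffith oxidation of the single free secondary alcohol; both α-methyls are already equatorial (thermodynamic cis,cis isomer), so nothing can epimerise.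

**Step 5**
Reactants: 8 meso ketone
Product: 10 trimethyl[(2,5,8,8,10-pentamethyl-7,9-dioxabicyclo[4.3.1]dec-3-en-4-yl)oxy]silane (single enantiomer; the new CH= carbon is bonded to the former (R)-α-carbon of 8), via β-keto silane 9 (not isolated)
Conditions: Sc(OTf)3 (10 mol %), chiral pybox ligand L* (12 mol %), TMSCHN2 (1.3 equiv), PhMe, 4 Å MS, −78 → −30 °C; then rt
Reagents that add atoms: trimethylsilyldiazomethane C[Si](C)(C)C=[N+]=[N-]
Why: Proposed new method: a chiral Sc(III) Lewis acid binds the meso ketone, TMSCHN2 adds to the open exo face (the endo face is covered by the acetonide), and the catalyst selects one face of the prochiral diazo carbon; with the bulky TMS group held away from the metal-bound alkoxide only one of the two enantiotopic C(α)–C(O) bonds is antiperiplanar to the leaving N2 and undergoes the 1,2-shift (retention at the migrating carbon), after which a Sc-promoted 1,3-Brook shift gives the regiodefined enol silane; this sets the absolute configuration of the whole stereoarray and forms the C5–C6 bond; closest known reaction type is the Sc(OTf)3-catalysed Tiffeneau–Demjanov-type homologation of cycloalkanones with TMSCHN2 and the chiral Lewis-acid-catalysed insertions of aryldiazoalkanes or α-diazo esters into cyclobutanones and 4-substituted cyclohexanones, whereas selection between the enantiotopic migrating groups of an α,α′-disubstituted meso ketone with TMSCHN2 has not been shown.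

**Step 6**
Reactants: 10 cycloheptenyl silyl enol ether
Product: 12 methyl 2-[2,2,5-trimethyl-6-(1-oxopropan-2-yl)-1,3-dioxan-4-yl]propanoate (C5 aldehyde, C11 methyl ester, 7,9-O-isopropylidene; C6–C10 all-anti as in the target), via aldehyde acid 11 (not isolated)
Conditions: O3, CH2Cl2/MeOH 4:1, −78 °C; Me2S, −78 → 0 °C; then TMSCHN2, PhMe/MeOH, 0 °C
Reagents that add atoms: ozone [O-][O+]=O; trimethylsilyldiazomethane C[Si](C)(C)C=[N+]=[N-]
Why: Ozonolysis of the electron-rich silyl enol ether cuts the C5=C11 bond to a C5 aldehyde and a C11 acid (esterified in the same pot), so the two chain ends are chemically different and no stereocentre is touched.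

**Step 7**
Reactants: 12 aldehyde ester
Product: 13 methyl ester of the C3–C11 fragment with 5-OH, 4-Me and a terminal vinyl group (4,5-syn, 5,6-anti)
Conditions: (Z)-crotyl-Bpin (1.5 equiv), PhMe, 4 Å MS, rt, 48 h; aq. NaHCO3
Reagents that add atoms: (Z)-crotylboronic acid pinacol ester C/C=C\CB1OC(C)(C)C(C)(C)O1
Why: Type-I allylboration through a chair transition state: the (Z)-crotyl geometry gives 4,5-syn, and the intrinsic anti-Felkin preference of (Z)-crotylboronates with α-methyl aldehydes (no syn-pentane clash with the C6 methyl) gives 5,6-anti (dr about 9:1 expected).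

**Step 8**
Reactants: 13 hydroxy ester
Product: 14 hydroxy aldehyde (C11 CHO, C5 OH, C3=C vinyl)
Conditions: DIBAL-H (2.2 equiv), CH2Cl2, −78 °C; Rochelle salt
Reagents that add atoms: none
Why: Partial DIBAL-H reduction of an α-branched methyl ester; the tetrahedral aluminate, chelated by the acetonide oxygen, survives at −78 °C and gives the aldehyde on work-up without epimerising C10.

**Step 9**
Reactants: 14 hydroxy aldehyde; 15 acrylic acid
Product: 16 (E)-enoic acid aldehyde (C1 CO2H, C2=C3 E, C11 CHO)
Conditions: Hoveyda–Grubbs II (5 mol %), 15 (5 equiv), CH2Cl2, 40 °C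
Reagents that add atoms: none
Why: Olefin cross-metathesis of a terminal olefin with acrylic acid gives the E-enoic acid; the aldehyde and free alcohol are tolerated by the Ru catalyst.

**Step 10**
Reactants: 16 enoic acid aldehyde
Product: 17 C1–C13 acid with 5-OH, 11-OH, 7,9-O-isopropylidene and a terminal C13 vinyl group
Conditions: (Z)-crotyl-Bpin (2 equiv), CH2Cl2, rt, 48 h; aq. work-up
Reagents that add atoms: (Z)-crotylboronic acid pinacol ester C/C=C\CB1OC(C)(C)C(C)(C)O1
Why: Same type-I (Z)-crotylboration at the locally mirror-image terminus, giving 11,12-syn and 10,11-anti by the same intrinsic anti-Felkin preference; the boronate tolerates the free acid and alcohol.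

**Step 11**
Reactants: 18 3-methylbut-3-en-2-one; 19 1,4-benzoquinone
Product: 23 6-hydroxy-7-methylnaphthalene-1,4-dione, via siloxy diene 20 (not isolated), via cis cycloadduct 21 (not isolated), via aryl silyl ether 22 (not isolated)
Conditions: 18, TMSOTf, Et3N, Et2O, 0 °C, pentane extraction; then 19 (3.1 equiv), PhMe, 25 → 60 °C; then 1 M HCl, THF
Reagents that add atoms: none
Why: Diels–Alder reaction of the 2-siloxydiene with benzoquinone, then enolisation and dehydrogenation by excess quinone, builds the benzenoid ring with OH at C6 and Me at C7 by construction.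

**Step 12**
Reactants: 23 6-hydroxy-7-methylnaphthalene-1,4-dione
Product: 24 5-bromo-6-hydroxy-7-methylnaphthalene-1,4-dione
Conditions: NBS, MeCN, 0 °C → rt, dark
Reagents that add atoms: N-bromosuccinimide O=C1CCC(=O)N1Br
Why: Electrophilic aromatic bromination ortho to the phenol at C5, the only free activated position (the other ortho position carries the methyl).

**Step 13**
Reactants: 24 bromonaphthoquinone
Product: 26 2-amino-5-bromo-6-hydroxy-7-methylnaphthalene-1,4-dione, via azido hydroquinone 25 (not isolated)
Conditions: NaN3, AcOH/H2O/THF, rt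
Reagents that add atoms: sodium azide [Na+].[N-]=[N+]=[N-]
Why: Conjugate addition of azide followed by internal redox with loss of N2 (the known azide route to aminoquinones); attack at C2 is expected because the 6-OH donates into C1=O through C8a, leaving C4=O as the acceptor.

**Step 14**
Reactants: 26 aminobromonaphthoquinone
Product: 27 2-amino-6-hydroxy-7-methyl-5-(2-methylprop-2-enoyl)naphthalene-1,4-dione
Conditions: CO (3 bar), tributyl(isopropenyl)stannane, Pd(PPh3)4 (5 mol %), PhMe, 90 °C
Reagents that add atoms: carbon monoxide [C-]#[O+]; tributyl(isopropenyl)stannane CCCC[Sn](CCCC)(CCCC)C(C)=C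
Why: Carbonylative Stille coupling (oxidative addition, CO insertion, transmetallation, reductive elimination) under neutral conditions that the quinone, vinylogous amide and phenol tolerate.

**Step 15**
Reactants: 17 C1–C13 olefin acid; 27 aryl isopropenyl ketone
Product: 28 7,9-O-isopropylidene derivative of the target
Conditions: Hoveyda–Grubbs II (10 mol %), 27 (2.5 equiv), 1,2-dichloroethane, 50 °C
Reagents that add atoms: none
Why: Cross-metathesis of a terminal olefin with a 1,1-disubstituted enone gives the thermodynamically favoured (E)-trisubstituted enone; the electron-poor enoic acid olefin is inert and quinones are compatible with Ru metathesis.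

**Step 16**
Reactants: 28 acetonide of the target
Product: 29 CNP0336625.1 (target)
Conditions: AcOH/H2O 4:1, 40 °C
Reagents that add atoms: none
Why: Mild acid-catalysed hydrolysis of the syn-1,3-diol acetonide; no base is used, so oxa-Michael addition to the enone or enoate is avoided.

**Compound list**
1 | pentan-3-one | CCC(=O)CC | starting material
2 | methylmalonyl dichloride (2-methylpropanedioyl dichloride) | CC(C(=O)Cl)C(=O)Cl | starting material
3 | (Z)-tert-butyldimethyl(pent-2-en-3-yloxy)silane (not isolated) | C/C=C(/CC)O[Si](C)(C)C(C)(C)C | intermediate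
4 | 5-(tert-butyldimethylsilyloxy)-2,4,6-trimethylbenzene-1,3-diol (not isolated) | Cc1c(O)c(C)c(O[Si](C)(C)C(C)(C)C)c(C)c1O | intermediate
5 | 2,4,6-trimethylbenzene-1,3,5-triol | Cc1c(O)c(C)c(O)c(C)c1O | intermediate
6 | all-cis-2,4,6-trimethylcyclohexane-1,3,5-triol (achiral) | O[C@@H]1[C@H](C)[C@H](O)[C@H](C)[C@H](O)[C@@H]1C | intermediate
7 | meso 3,3,6,8,9-pentamethyl-2,4-dioxabicyclo[3.3.1]nonan-7-ol, all carbocycle substituents cis | O[C@@H]1[C@H](C)[C@@H]2OC(C)(C)O[C@@H]([C@H]2C)[C@@H]1C | intermediate
8 | meso 3,3,6,8,9-pentamethyl-2,4-dioxabicyclo[3.3.1]nonan-7-one, methyls and ring oxygens cis on the carbocycle | O=C1[C@H](C)[C@@H]2OC(C)(C)O[C@@H]([C@H]2C)[C@@H]1C | intermediate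
9 | 2,5,8,8,10-pentamethyl-3-(trimethylsilyl)-7,9-dioxabicyclo[4.3.1]decan-4-one (not isolated; configuration at the silyl-bearing carbon not assigned, lost in the Brook shift) | C[Si](C)(C)C1[C@H](C)[C@@H]2OC(C)(C)O[C@@H]([C@H]2C)[C@H](C)C1=O | intermediate
10 | trimethyl[(2,5,8,8,10-pentamethyl-7,9-dioxabicyclo[4.3.1]dec-3-en-4-yl)oxy]silane, single enantiomer | C[Si](C)(C)OC1=C[C@H](C)[C@@H]2OC(C)(C)O[C@@H]([C@H]2C)[C@@H]1C | intermediate
11 | 2-[2,2,5-trimethyl-6-(1-oxopropan-2-yl)-1,3-dioxan-4-yl]propanoic acid (not isolated), stereocentres as target C6–C10 | OC(=O)[C@@H](C)[C@H]1OC(C)(C)O[C@@H]([C@@H](C)C=O)[C@@H]1C | intermediate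
12 | methyl 2-[2,2,5-trimethyl-6-(1-oxopropan-2-yl)-1,3-dioxan-4-yl]propanoate, stereocentres as target C6–C10 | COC(=O)[C@@H](C)[C@H]1OC(C)(C)O[C@@H]([C@@H](C)C=O)[C@@H]1C | intermediate
13 | C3–C11 hydroxy ester (C11 CO2Me, 7,9-acetonide, 5-OH, 4-Me, C3 vinyl; configuration as target C4–C10) | COC(=O)[C@@H](C)[C@H]1OC(C)(C)O[C@@H]([C@@H](C)[C@@H](O)[C@H](C)C=C)[C@@H]1C | intermediate
14 | C3–C11 hydroxy aldehyde (C11 CHO) | O=C[C@@H](C)[C@H]1OC(C)(C)O[C@@H]([C@@H](C)[C@@H](O)[C@H](C)C=C)[C@@H]1C | intermediate
15 | acrylic acid | C=CC(=O)O | starting material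
16 | C1–C11 (E)-enoic acid aldehyde | O=C[C@@H](C)[C@H]1OC(C)(C)O[C@@H]([C@@H](C)[C@@H](O)[C@H](C)/C=C/C(=O)O)[C@@H]1C | intermediate
17 | C1–C13 (E)-enoic acid with 5-OH, 11-OH, 7,9-acetonide and C13 vinyl; configuration as target C4–C12 | C=C[C@H](C)[C@@H](O)[C@@H](C)[C@H]1OC(C)(C)O[C@@H]([C@@H](C)[C@@H](O)[C@H](C)/C=C/C(=O)O)[C@@H]1C | intermediate
18 | 3-methylbut-3-en-2-one | CC(=O)C(C)=C | starting material
19 | 1,4-benzoquinone | O=C1C=CC(=O)C=C1 | starting material
20 | trimethyl[(3-methylbuta-1,3-dien-2-yl)oxy]silane (not isolated) | C=C(C)C(=C)O[Si](C)(C)C | intermediate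
21 | (±)-cis-7-methyl-6-(trimethylsilyloxy)-4a,5,8,8a-tetrahydronaphthalene-1,4-dione (not isolated; one enantiomer drawn) | O=C1C=CC(=O)[C@H]2CC(O[Si](C)(C)C)=C(C)C[C@@H]12 | intermediate
22 | 7-methyl-6-(trimethylsilyloxy)naphthalene-1,4-dione (not isolated) | Cc1cc2C(=O)C=CC(=O)c2cc1O[Si](C)(C)C | intermediate
23 | 6-hydroxy-7-methylnaphthalene-1,4-dione | Cc1cc2C(=O)C=CC(=O)c2cc1O | intermediate
24 | 5-bromo-6-hydroxy-7-methylnaphthalene-1,4-dione | Brc1c(O)c(C)cc2c1C(=O)C=CC2=O | intermediate
25 | 2-azido-5-bromo-7-methylnaphthalene-1,4,6-triol (not isolated) | Brc1c(O)c(C)cc2c(O)c(N=[N+]=[N-])cc(O)c12 | intermediate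
26 | 2-amino-5-bromo-6-hydroxy-7-methylnaphthalene-1,4-dione | Brc1c(O)c(C)cc2c1C(=O)C=C(N)C2=O | intermediate
27 | 2-amino-6-hydroxy-7-methyl-5-(2-methylprop-2-enoyl)naphthalene-1,4-dione | CC(=C)C(=O)c1c(O)c(C)cc2c1C(=O)C=C(N)C2=O | intermediate
28 | 7,9-O-isopropylidene derivative of the target | C/C(=C\[C@H](C)[C@@H](O)[C@@H](C)[C@H]1OC(C)(C)O[C@@H]([C@@H](C)[C@@H](O)[C@H](C)/C=C/C(=O)O)[C@@H]1C)C(=O)c2c(O)c(C)cc3c2C(=O)C=C(N)C3=O | intermediate
29 | CNP0336625.1 | C/C(=C\[C@H](C)[C@@H](O)[C@@H](C)[C@@H](O)[C@@H](C)[C@@H](O)[C@@H](C)[C@@H](O)[C@H](C)/C=C/C(=O)O)C(=O)c1c(O)c(C)cc2c1C(=O)C=C(N)C2=O | target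

**Totals**
Total step count: 16 (telescoped one-pot sequences counted as one step).
Longest linear sequence: 12 steps (steps 1–10, 15, 16); the arene branch (steps 11–14) joins at step 15.

**Three steps most likely to fail, with fallbacks**

Step 5 (the proposed new desymmetrising ring expansion) may give low enantioselectivity, or epoxide instead of migration. The fallback uses only known chemistry and moves the desymmetrisation to an enzyme; it sets out from 8 and returns at 12. Ketone 8 is homologated with TMSCHN2 and Sc(OTf)3 without ligand (the known achiral reaction) to the racemic enol silane F1. Ozonolysis of F1 with LiAlH4 reductive work-up reduces both termini and restores the mirror plane in the meso diol F2. Lipase-catalysed mono-acetylation with vinyl acetate, with the enzyme screened for the required sense, gives the monoacetate F3, which carries the acetate on the CH2OH next to the future C6. Direct oxidative esterification of the free primary alcohol (PDC, MeOH, DMF) gives the acetoxy methyl ester F4. Methanolysis (K2CO3, MeOH, 0 °C) gives the hydroxy ester F5, and Dess–Martin oxidation then returns the route to 12.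

Step 15 (CM of a branched terminal olefin with a hindered 1,1-disubstituted aryl enone) may stall at homodimer or give low conversion. The fallback sets out from 17 and returns at 28. Compound 17 undergoes CM with commercial isopropenylboronic acid pinacol ester (used in excess; a known route to trisubstituted alkenyl boronates) to give the alkenyl boronate F6, in which the chain is trans to boron. A carbonylative Suzuki–Miyaura coupling of F6 with the aryl bromide 26 (CO, Pd(dppf)Cl2, K2CO3, dioxane) then gives 28, and step 14 is no longer needed.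

Step 1 (Effenberger-type annulation on an acyclic ketone) may stop at O-cyclisation. The fallback sets out from 1 and 2 (through 3) and returns at 5. The O-cyclised product, 6-ethyl-4-hydroxy-3,5-dimethyl-2H-pyran-2-one F7, is accepted as the intermediate. It is opened with Mg(OMe)2 in MeOH to methyl 2,4-dimethyl-3,5-dioxoheptanoate F8, and a Claisen (Dieckmann-type) cyclisation with NaH in refluxing THF, followed by acidification, gives 5.

**Further compounds**
F1 | step 5 | racemic 10 (one enantiomer drawn) | C[Si](C)(C)OC1=C[C@H](C)[C@@H]2OC(C)(C)O[C@@H]([C@H]2C)[C@@H]1C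
F2 | step 5 | meso 2,2'-(2,2,5-trimethyl-1,3-dioxane-4,6-diyl)di(propan-1-ol), configuration as target C6–C10 | OC[C@@H](C)[C@H]1OC(C)(C)O[C@@H]([C@@H](C)CO)[C@@H]1C
F3 | step 5 | monoacetate of F2 (acetate on the C5-side CH2OH) | OC[C@@H](C)[C@H]1OC(C)(C)O[C@@H]([C@@H](C)COC(C)=O)[C@@H]1C
F4 | step 5 | acetoxy methyl ester (C11 CO2Me, C5 CH2OAc) | COC(=O)[C@@H](C)[C@H]1OC(C)(C)O[C@@H]([C@@H](C)COC(C)=O)[C@@H]1C
F5 | step 5 | hydroxy methyl ester (C11 CO2Me, C5 CH2OH) | COC(=O)[C@@H](C)[C@H]1OC(C)(C)O[C@@H]([C@@H](C)CO)[C@@H]1C
F6 | step 15 | C1–C14 alkenyl pinacol boronate of 17 (chain trans to boron) | C/C(=C\[C@H](C)[C@@H](O)[C@@H](C)[C@H]1OC(C)(C)O[C@@H]([C@@H](C)[C@@H](O)[C@H](C)/C=C/C(=O)O)[C@@H]1C)B2OC(C)(C)C(C)(C)O2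
F7 | step 1 | 6-ethyl-4-hydroxy-3,5-dimethyl-2H-pyran-2-one | CCC1=C(C)C(O)=C(C)C(=O)O1
F8 | step 1 | methyl 2,4-dimethyl-3,5-dioxoheptanoate (epimer mixture) | CCC(=O)C(C)C(=O)C(C)C(=O)OC
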